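**Retrosynthetic overview**

1. Eriolangin ⇒ 8-deoxy seco-acid 28 by opening the lactone C8–O bond. The strategy rests on the C8 methylene of the cyclohexene ring (C5–C10) lying γ to the C12 carboxyl of the C7 acrylic acid (C12–C11–C7–C8), so that a hydroxyl delivered to C8 cis to C7–C11 closes the γ-lactone.
2. 28 ⇒ keto ester 18 by O6 angeloylation, C11 methylenation and trans reduction of the C6 ketone.
3. 18 ⇒ enone 11 by SAMP-hydrazone α′-alkylation at C7 with a bromoacetate; this sets C7, which then controls C6.
4. 11 ⇒ 2-alkylcyclohexane-1,3-dione 5 (enol triflate, hydroxymethyl Stille coupling, ozonolysis of the prenyl end) ⇒ δ-keto ester 4 from (S)-citronellic acid, which supplies C4.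
5. Ring order: cyclohexene ring first (step 2), γ-lactone last (step 16).

Key step: step 16

Remark: locants are eudesmane-type (ring C5–C10, C11–C13 acrylate, C14 hydroxymethyl, C1–C4 and C15 side chain). It is assumed that a P450 accepting 28 can be found by screening and directed evolution.

**Route**

Step 1
Reactants: 1 (S)-citronellic acid; 2 (4-ethoxy-4-oxobutyl)zinc bromide
Product: 4 ethyl (7S)-7,11-dimethyl-5-oxododec-10-enoate, via (S)-citronelloyl chloride 3 (not isolated)
Conditions: (COCl)2, cat. DMF, CH2Cl2, 0 °C; evaporate; then 2 (0.5 M in THF), Pd(PPh3)4 (3 mol%), THF, 0 °C → rt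
Reagents that add atoms: none
Why: Negishi acylation of a functionalised alkylzinc with an acid chloride should give the δ-keto ester cleanly, and the C4 stereocentre, β to the new ketone, cannot epimerise.

Step 2
Reactants: 4 ethyl (7S)-7,11-dimethyl-5-oxododec-10-enoate
Product: 5 2-[(2S)-6-methylhept-5-en-2-yl]cyclohexane-1,3-dione
Conditions: KOtBu (2.2 equiv), THF, 0 °C → rt; 1 M HCl
Reagents that add atoms: none
Why: Dieckmann-type intramolecular Claisen condensation, in which the ketone enolate at C5 attacks the ester, should close the six-membered 1,3-dione because every other enolate would form a four-membered ring.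

Step 3
Reactants: 5 2-[(2S)-6-methylhept-5-en-2-yl]cyclohexane-1,3-dione
Product: 6 2-[(2S)-6-methylhept-5-en-2-yl]-3-oxocyclohex-1-en-1-yl trifluoromethanesulfonate
Conditions: Tf2O, pyridine, CH2Cl2, −78 → 0 °C
Reagents that add atoms: trifluoromethanesulfonic anhydride, O=S(=O)(OS(=O)(=O)C(F)(F)F)C(F)(F)F
Why: O-triflation of the enol of the C2-symmetric dione (enol triflate formation) can give only one vinylogous acyl triflate.

Step 4
Reactants: 6 the enol triflate; 7 (tributylstannyl)methanol
Product: 8 3-(hydroxymethyl)-2-[(2S)-6-methylhept-5-en-2-yl]cyclohex-2-en-1-one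
Conditions: Pd(PPh3)4 (5 mol%), LiCl, 1,4-dioxane, 100 °C
Reagents that add atoms: none
Why: Stille coupling of the activated β-triflyloxy enone with the hydroxymethylstannane, which transfers its α-oxygenated alkyl group in preference to butyl, should install C14 without transposing the enone.

Step 5
Reactants: 8 3-(hydroxymethyl)-2-[(2S)-6-methylhept-5-en-2-yl]cyclohex-2-en-1-one
Product: 10 3-(hydroxymethyl)-2-[(2S)-5-hydroxypentan-2-yl]cyclohex-2-en-1-one, via keto aldehyde 9 (not isolated)
Conditions: O3, CH2Cl2/MeOH, −78 °C (Sudan III end point); Me2S; then NaBH4, −78 → −40 °C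
Reagents that add atoms: ozone, [O-][O+]=O
Why: Ozonolysis should be selective for the electron-rich trisubstituted alkene over the conjugated tetrasubstituted enone, and borohydride at low temperature should reduce the aldehyde but not the hindered enone (chemoselective reduction).

Step 6
Reactants: 10 the enone diol
Product: 11 3-{[tert-butyl(dimethyl)silyl]oxymethyl}-2-[(2S)-5-{[tert-butyl(dimethyl)silyl]oxy}pentan-2-yl]cyclohex-2-en-1-one
Conditions: TBSCl (2.5 equiv), imidazole, DMF, rt
Reagents that add atoms: tert-butyldimethylsilyl chloride, CC(C)(C)[Si](C)(C)Cl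
Why: Silyl ether formation on two unhindered primary alcohols is routine and leaves only the ketone reactive.

Step 7
Reactants: 11 the bis-silyl enone; 12 (S)-1-amino-2-(methoxymethyl)pyrrolidine (SAMP)
Product: 13 (E)-SAMP hydrazone of 11
Conditions: 12 (1.5 equiv), cat. TsOH, cyclohexane, reflux (Dean–Stark)
Reagents that add atoms: none
Why: Hydrazone condensation with azeotropic water removal should proceed at the ketone, with the N–N bond turned away from the substituted C5 and toward C7.

Step 8
Reactants: 14 bromoacetyl bromide; 15 2-(trimethylsilyl)ethanol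
Product: 16 2-(trimethylsilyl)ethyl bromoacetate
Conditions: pyridine, CH2Cl2, 0 °C
Reagents that add atoms: none
Why: Acylation of a primary alcohol by an acyl bromide (esterification) gives the fluoride-labile ester electrophile.

Step 9
Reactants: 13 the SAMP hydrazone; 16 2-(trimethylsilyl)ethyl bromoacetate
Product: 17 (7S)-C7-alkylated SAMP hydrazone (2-(trimethylsilyl)ethyl ester)
Conditions: LDA, THF, 0 °C; then 16, −100 → −78 °C
Reagents that add atoms: none
Why: Enders SAMP-hydrazone α-alkylation: kinetic deprotonation at C7 gives the lithium-chelated azaenolate, which the bromoacetate should attack on the face opposite the methoxymethyl-pyrrolidine shielding, setting C7 as S (C11 on the face that later carries the lactone oxygen) independently of the remote C4 centre.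

Step 10
Reactants: 17 the alkylated hydrazone
Product: 18 2-(trimethylsilyl)ethyl 2-[(1S)-4-{[tert-butyl(dimethyl)silyl]oxymethyl}-3-[(2S)-5-{[tert-butyl(dimethyl)silyl]oxy}pentan-2-yl]-2-oxocyclohex-3-en-1-yl]acetate
Conditions: sat. aq. oxalic acid, Et2O, rt
Reagents that add atoms: water, O
Why: Two-phase oxalic acid hydrolysis of the hydrazone should release the ketone without epimerising C7 and returns the auxiliary.

Step 11
Reactants: 18 the keto ester
Product: 19 2-(trimethylsilyl)ethyl 2-[(1S,2S)-2-hydroxy-4-(silyloxymethyl)-3-(silyloxypentan-2-yl)cyclohex-3-en-1-yl]acetate (6S,7S; OH trans to the C7 side chain)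
Conditions: NaBH4, CeCl3·7H2O, MeOH, −78 °C
Reagents that add atoms: none
Why: Luche 1,2-reduction: axial hydride delivery to the half-chair enone with the C7 substituent pseudo-equatorial should give the pseudo-equatorial 6-hydroxyl trans to C7 (substrate control), and the ester is untouched.

Step 12
Reactants: 19 the hydroxy ester
Product: 20 6-O-trimethylsilyl ether of 19
Conditions: TMSCl, imidazole, CH2Cl2, 0 °C
Reagents that add atoms: chlorotrimethylsilane, C[Si](C)(C)Cl
Why: Transient silylation masks the 6-hydroxyl so that the following enolate chemistry cannot lactonise it onto C12.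

Step 13
Reactants: 20 the TMS ether
Product: 24 2-(trimethylsilyl)ethyl 2-[(1S,2S)-2-hydroxy-4-(silyloxymethyl)-3-(silyloxypentan-2-yl)cyclohex-3-en-1-yl]acrylate, via Mannich base 21 (not isolated), via trimethylammonium iodide 22 (not isolated), via O-TMS acrylate 23 (not isolated)
Conditions: LDA, THF, −78 °C; CH2=NMe2+ I−, −78 → 0 °C; MeI, MeOH, rt; sat. aq. NaHCO3, CH2Cl2; citric acid, MeOH, 0 °C
Reagents that add atoms: Eschenmoser's salt, C=[N+](C)C.[I-]
Why: Eschenmoser α-methylenation (ester enolate Mannich reaction, N-quaternisation, E1cB elimination) should build the C11=C13 methylene, and the mild acid finish removes only the labile TMS ether.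

Step 14
Reactants: 24 the hydroxy acrylate; 25 angelic acid
Product: 27 6-O-angeloyl ester of 24, via angelic 2,4,6-trichlorobenzoic anhydride 26 (not isolated)
Conditions: 25, 2,4,6-trichlorobenzoyl chloride, Et3N, toluene, rt; then 24, 80 °C (no DMAP)
Reagents that add atoms: none
Why: Yamaguchi esterification through the mixed anhydride should acylate the hindered allylic alcohol, and leaving out the nucleophilic catalyst avoids Z to E isomerisation of the angelate.

Step 15
Reactants: 27 the fully protected angelate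
Product: 28 8-deoxy seco-acid: 2-[(1S,2S)-2-(angeloyloxy)-4-(hydroxymethyl)-3-[(2S)-5-hydroxypentan-2-yl]cyclohex-3-en-1-yl]acrylic acid
Conditions: TBAF, AcOH (1:1), THF, 0 °C → rt; pH 4 work-up
Reagents that add atoms: none
Why: Buffered fluoride should cleave both primary silyl ethers and fragment the 2-(trimethylsilyl)ethyl ester (β-silyl elimination) in one operation without acid that would ionise the allylic angelate.

Step 16
Reactants: 28 the 8-deoxy seco-acid
Product: 30 eriolangin, via 8-hydroxy seco-acid 29 (not isolated)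
Conditions: engineered cytochrome P450 (CYP71BL-type germacrene A acid 8-hydroxylase homologue or evolved P450BM3 variant) with reductase, cat. NADPH, glucose/glucose dehydrogenase, air, KPi buffer pH 7.4, 5% DMSO, 28 °C; then pH 4
Reagents that add atoms: dioxygen, O=O
Why: Proposed new method: the ferryl-oxo species (compound I) should abstract the C8 hydrogen that lies on the face of the C7 acrylic acid and return oxygen by rebound with retention, giving the (8R)-alcohol 29. The closest known reaction type is CYP71-family hydroxylation of germacrene A acid at C6 or C8 with spontaneous γ-lactonisation, together with engineered bacterial P450 hydroxylation of terpenoid acids, but no enzyme is known for this 6-acyloxy seco-eudesmane acid. The ring closes by 5-exo-trig acyl substitution of the 8-hydroxyl on the C12 carboxyl, which is possible only for the hydroxyl cis to C7–C11 and gives the cis-fused α-methylene-γ-lactone. The new C8 stereocentre is under enzyme (reagent) control, the fixed C7 configuration deciding which diastereotopic hydrogen faces the iron when the carboxylate is bound. The step needs site selectivity for C8 over the allylic C6, C9, C4 and C14 hydrogens and over epoxidation of C5=C10, and only carboxylate anchoring in the active site, which places the γ-carbon C8 at the oxo group, can provide it. The substrate helps by carrying the same acrylic acid head group as the natural substrates and by needing no protecting groups or base afterwards.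

**Compound list**

1 | (S)-citronellic acid, (3S)-3,7-dimethyloct-6-enoic acid | OC(=O)C[C@@H](C)CCC=C(C)C | starting material
2 | (4-ethoxy-4-oxobutyl)zinc bromide | CCOC(=O)CCC[Zn]Br | starting material
3 | (S)-citronelloyl chloride | ClC(=O)C[C@@H](C)CCC=C(C)C | intermediate
4 | ethyl (7S)-7,11-dimethyl-5-oxododec-10-enoate | CCOC(=O)CCCC(=O)C[C@@H](C)CCC=C(C)C | intermediate
5 | 2-[(2S)-6-methylhept-5-en-2-yl]cyclohexane-1,3-dione | O=C1CCCC(=O)C1[C@@H](C)CCC=C(C)C | intermediate
6 | 2-[(2S)-6-methylhept-5-en-2-yl]-3-oxocyclohex-1-en-1-yl triflate | O=C1CCCC(OS(=O)(=O)C(F)(F)F)=C1[C@@H](C)CCC=C(C)C | intermediate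
7 | (tributylstannyl)methanol | CCCC[Sn](CCCC)(CCCC)CO | starting material
8 | 3-(hydroxymethyl)-2-[(2S)-6-methylhept-5-en-2-yl]cyclohex-2-en-1-one | O=C1CCCC(CO)=C1[C@@H](C)CCC=C(C)C | intermediate
9 | (4S)-4-[2-(hydroxymethyl)-6-oxocyclohex-1-en-1-yl]pentanal | O=C1CCCC(CO)=C1[C@@H](C)CCC=O | intermediate
10 | 3-(hydroxymethyl)-2-[(2S)-5-hydroxypentan-2-yl]cyclohex-2-en-1-one | O=C1CCCC(CO)=C1[C@@H](C)CCCO | intermediate
11 | bis-TBS ether of 10 | O=C1CCCC(CO[Si](C)(C)C(C)(C)C)=C1[C@@H](C)CCCO[Si](C)(C)C(C)(C)C | intermediate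
12 | SAMP, (S)-1-amino-2-(methoxymethyl)pyrrolidine | COC[C@@H]1CCCN1N | starting material
13 | (E)-SAMP hydrazone of 11 | C1CCC(CO[Si](C)(C)C(C)(C)C)=C([C@@H](C)CCCO[Si](C)(C)C(C)(C)C)/C1=N/N2CCC[C@H]2COC | intermediate
14 | bromoacetyl bromide | BrCC(Br)=O | starting material
15 | 2-(trimethylsilyl)ethanol | C[Si](C)(C)CCO | starting material
16 | 2-(trimethylsilyl)ethyl bromoacetate | BrCC(=O)OCC[Si](C)(C)C | intermediate
17 | (7S)-alkylated SAMP hydrazone | C[Si](C)(C)CCOC(=O)C[C@@H]1CCC(CO[Si](C)(C)C(C)(C)C)=C([C@@H](C)CCCO[Si](C)(C)C(C)(C)C)/C1=N/N2CCC[C@H]2COC | intermediate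
18 | keto ester (7S) | C[Si](C)(C)CCOC(=O)C[C@@H]1CCC(CO[Si](C)(C)C(C)(C)C)=C([C@@H](C)CCCO[Si](C)(C)C(C)(C)C)C1=O | intermediate
19 | trans hydroxy ester (6S,7S) | C[Si](C)(C)CCOC(=O)C[C@@H]1CCC(CO[Si](C)(C)C(C)(C)C)=C([C@@H](C)CCCO[Si](C)(C)C(C)(C)C)[C@H]1O | intermediate
20 | 6-O-TMS ether of 19 | C[Si](C)(C)CCOC(=O)C[C@@H]1CCC(CO[Si](C)(C)C(C)(C)C)=C([C@@H](C)CCCO[Si](C)(C)C(C)(C)C)[C@H]1O[Si](C)(C)C | intermediate
21 | Mannich base (C11 epimers) | C[Si](C)(C)CCOC(=O)C(CN(C)C)[C@@H]1CCC(CO[Si](C)(C)C(C)(C)C)=C([C@@H](C)CCCO[Si](C)(C)C(C)(C)C)[C@H]1O[Si](C)(C)C | intermediate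
22 | trimethylammonium iodide of 21 | C[Si](C)(C)CCOC(=O)C(C[N+](C)(C)C)[C@@H]1CCC(CO[Si](C)(C)C(C)(C)C)=C([C@@H](C)CCCO[Si](C)(C)C(C)(C)C)[C@H]1O[Si](C)(C)C.[I-] | intermediate
23 | O-TMS acrylate | C=C(C(=O)OCC[Si](C)(C)C)[C@@H]1CCC(CO[Si](C)(C)C(C)(C)C)=C([C@@H](C)CCCO[Si](C)(C)C(C)(C)C)[C@H]1O[Si](C)(C)C | intermediate
24 | hydroxy acrylate (6S,7S) | C=C(C(=O)OCC[Si](C)(C)C)[C@@H]1CCC(CO[Si](C)(C)C(C)(C)C)=C([C@@H](C)CCCO[Si](C)(C)C(C)(C)C)[C@H]1O | intermediate
25 | angelic acid, (Z)-2-methylbut-2-enoic acid | C/C=C(/C)C(=O)O | starting material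
26 | angelic 2,4,6-trichlorobenzoic anhydride | C/C=C(/C)C(=O)OC(=O)c1c(Cl)cc(Cl)cc1Cl | intermediate
27 | protected 6-O-angeloyl seco-ester | C=C(C(=O)OCC[Si](C)(C)C)[C@@H]1CCC(CO[Si](C)(C)C(C)(C)C)=C([C@@H](C)CCCO[Si](C)(C)C(C)(C)C)[C@H]1OC(=O)/C(C)=C\C | intermediate
28 | 8-deoxy seco-acid (key-step precursor) | C=C(C(=O)O)[C@@H]1CCC(CO)=C([C@@H](C)CCCO)[C@H]1OC(=O)/C(C)=C\C | intermediate
29 | (8R)-8-hydroxy seco-acid | C=C(C(=O)O)[C@@H]1[C@H](O)CC(CO)=C([C@@H](C)CCCO)[C@H]1OC(=O)/C(C)=C\C | intermediate
30 | eriolangin | C=C1C(=O)O[C@@H]2CC(CO)=C([C@@H](C)CCCO)[C@@H](OC(=O)/C(C)=C\C)[C@H]12 | target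

**Step count**

Total: 16 steps. Longest linear sequence: 15 steps (steps 1–7 and 9–16; step 8 is a one-step branch).

**Steps most likely to fail**

Step 16 (Proposed new method). No enzyme may turn the substrate over. Oxidation may be diverted to the allylic hydrogens at C6, C9, C4 or C14, or to epoxidation of C5=C10. Oxygen may also be delivered to the C8 face trans to C7–C11, so that the hydroxy acid cannot lactonise.
Fallback, by known chemistry, sets out from hydrazone 17 and moves the C8–O bond formation to the ketone stage, where C6 carries no hydrogen and the ring alkene is deactivated by conjugation. Aluminium amide aminolysis of the ester (AlMe3, NH4Cl, CH2Cl2, 40 °C) should give the primary amide hydrazone F1. Oxalic acid hydrolysis gives the keto amide F2. A Hofmann–Löffler–Freytag-type amidyl radical lactonisation (PhI(OAc)2, I2, visible light, CH2Cl2; aqueous acid work-up) should then proceed through the N-iodoamide, 1,5-hydrogen transfer from C8 (the only γ-hydrogen left), iodine transfer, closure through the amide oxygen and hydrolysis of the iminolactone to the cis-fused keto lactone F3. Corey–Bakshi–Shibata reduction with (R)-Me-CBS and catecholborane should give the 6S alcohol, hydroxy lactone F4, under catalyst control. Transient TMS protection and Eschenmoser methylenation of the lactone enolate give the methylene hydroxy lactone F5. Yamaguchi angeloylation gives bis-silyl eriolangin F6, and HF·pyridine in THF returns to the route at 30.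

Step 9 (with step 7). Hydrazone formation on the hindered 2,3-disubstituted enone may stall. Deprotonation may occur at the γ positions (C9, C14) instead of C7. Facial selectivity of the azaenolate alkylation may be low.
Fallback sets out from enone 11 and replaces auxiliary control by catalyst control plus a self-sorting separation. Direct kinetic enolate alkylation (LDA, THF, −78 °C; 16) should give the C7-epimeric keto ester F7. Corey–Bakshi–Shibata reduction with (R)-Me-CBS and BH3·SMe2 should set C6 as S in both epimers. The trans isomer is 19. The cis (6S,7R) hydroxy ester F8 lactonises on PPTS treatment to the cis-fused 6,12-lactone F9, which is removed by chromatography. The route is rejoined at 19.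

Step 14. Acylation of the hindered allylic 6-hydroxyl may be slow. The hydroxyl may instead close onto C12 to the trans-fused lactone on heating with base. The angelate may isomerise to the tiglate.
Fallback sets out from 24 and builds the Z-alkene after acylation. Carbodiimide coupling at 0 °C with 2-[bis(2,2,2-trifluoroethoxy)phosphoryl]propanoic acid (DCC, cat. DMAP, CH2Cl2) should give the phosphonate ester F10. Still–Gennari olefination (KHMDS, 18-crown-6, THF, −78 °C; acetaldehyde) should give the Z-2-methylbut-2-enoate and return to the route at 27.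

**Further compounds**

F1 | step 16 | primary amide SAMP hydrazone | NC(=O)C[C@@H]1CCC(CO[Si](C)(C)C(C)(C)C)=C([C@@H](C)CCCO[Si](C)(C)C(C)(C)C)/C1=N/N2CCC[C@H]2COC
F2 | step 16 | keto amide | NC(=O)C[C@@H]1CCC(CO[Si](C)(C)C(C)(C)C)=C([C@@H](C)CCCO[Si](C)(C)C(C)(C)C)C1=O
F3 | step 16 | cis-fused 8,12-keto lactone | O=C1C[C@@H]2[C@H](O1)CC(CO[Si](C)(C)C(C)(C)C)=C([C@@H](C)CCCO[Si](C)(C)C(C)(C)C)C2=O
F4 | step 16 | (6S)-hydroxy lactone | O=C1C[C@@H]2[C@H](O1)CC(CO[Si](C)(C)C(C)(C)C)=C([C@@H](C)CCCO[Si](C)(C)C(C)(C)C)[C@H]2O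
F5 | step 16 | α-methylene hydroxy lactone | C=C1C(=O)O[C@@H]2CC(CO[Si](C)(C)C(C)(C)C)=C([C@@H](C)CCCO[Si](C)(C)C(C)(C)C)[C@@H](O)[C@H]12
F6 | step 16 | 1,14-bis-O-TBS eriolangin | C=C1C(=O)O[C@@H]2CC(CO[Si](C)(C)C(C)(C)C)=C([C@@H](C)CCCO[Si](C)(C)C(C)(C)C)[C@@H](OC(=O)/C(C)=C\C)[C@H]12
F7 | step 9 | C7-epimeric keto ester | C[Si](C)(C)CCOC(=O)CC1CCC(CO[Si](C)(C)C(C)(C)C)=C([C@@H](C)CCCO[Si](C)(C)C(C)(C)C)C1=O
F8 | step 9 | cis (6S,7R) hydroxy ester | C[Si](C)(C)CCOC(=O)C[C@H]1CCC(CO[Si](C)(C)C(C)(C)C)=C([C@@H](C)CCCO[Si](C)(C)C(C)(C)C)[C@H]1O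
F9 | step 9 | cis-fused 6,12-lactone | O=C1C[C@H]2CCC(CO[Si](C)(C)C(C)(C)C)=C([C@@H](C)CCCO[Si](C)(C)C(C)(C)C)[C@H]2O1
F10 | step 14 | 6-O-phosphonopropionate | C=C(C(=O)OCC[Si](C)(C)C)[C@@H]1CCC(CO[Si](C)(C)C(C)(C)C)=C([C@@H](C)CCCO[Si](C)(C)C(C)(C)C)[C@H]1OC(=O)C(C)P(=O)(OCC(F)(F)F)OCC(F)(F)F
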